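**Plan**
- The last two steps only adjust oxidation level: the C5'–OH of the target is traced back to a C5'–OMe phenol through the para-quinone.
- Ring B (C1'–C6') has oxygens on C2' and C5' para to each other and an OMe on C4' next to C5'. This 4-alkoxyphenol pattern is what an alkenyl(alkoxy)carbene chromium complex, a terminal alkyne and one CO assemble, so ring B is cut at C5'–C6', C1'–C2' and C2'–C3'.
- The alkyne is cut at C2–C(sp) (2-iodochromone plus silylacetylene), and ring C at O1–C2/C2–C3, back to an ω-methoxy ketone made from 1,2,3-trimethoxybenzene (ring A).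
- Forward order: ring A is bought, ring C is closed in step 2, the alkyne is attached in steps 3–5, ring B is closed in step 7, and C5'–OH is unmasked in steps 8–9.
- Stereochemistry: the target has no stereocentre; only the regiochemistry of ring B formation has to be controlled.

Key step: step 7

Remark: the enaminone 6 is drawn Z, but its geometry has no bearing on the product. The η6 complex 19 is written in SMILES as the arene and the Cr(CO)3 fragment joined by a dot.

**Route**

Step 1
Reactants: 1 1,2,3-trimethoxybenzene; 2 methoxyacetyl chloride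
Product: 4 1-(2-hydroxy-3,4-dimethoxyphenyl)-2-methoxyethan-1-one, via trimethoxyphenyl ketone 3 (not isolated)
Conditions: AlCl3 (2.5 equiv), CH2Cl2, 0 °C → reflux; aq. HCl work-up
Reagents that add atoms: methoxyacetyl chloride 2, COCC(=O)Cl
Why: Friedel–Crafts acylation should occur at C4 of 1 (para to one OMe, ortho to another), and the aluminium chelate between the new ketone and the flanking OMe should then be cleaved selectively, the usual tandem acylation/ortho-demethylation of 1,2,3-trimethoxybenzene.

Step 2
Reactants: 4 1-(2-hydroxy-3,4-dimethoxyphenyl)-2-methoxyethan-1-one; 5 N,N-dimethylformamide dimethyl acetal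
Product: 7 3,7,8-trimethoxychromen-4-one, via enaminone 6 (not isolated)
Conditions: Me2NCH(OMe)2, toluene, 100 °C; then AcOH, 60 °C
Reagents that add atoms: N,N-dimethylformamide dimethyl acetal 5, COC(OC)N(C)C
Why: Condensation of the activated α-methylene with the amide acetal should give the enaminone, and addition–elimination by the phenol should close ring C with loss of dimethylamine, the enaminone route to 3-substituted chromones.

Step 3
Reactants: 7 3,7,8-trimethoxychromen-4-one
Product: 9 2-iodo-3,7,8-trimethoxychromen-4-one, via 2-lithiochromone 8 (not isolated)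
Conditions: LiN(iPr)2, THF, −78 °C (7 added to the base); then I2, THF, −78 → 0 °C
Reagents that add atoms: iodine, II
Why: C2–H is the most acidic C–H of 7 (sp2, next to the ring oxygen, flanked by the 3-OMe, β to the carbonyl), so directed C2-lithiation of the chromone followed by iodine quench should give the 2-iodide.

Step 4
Reactants: 9 2-iodo-3,7,8-trimethoxychromen-4-one; 10 trimethylsilylacetylene
Product: 11 3,7,8-trimethoxy-2-[(trimethylsilyl)ethynyl]chromen-4-one
Conditions: PdCl2(PPh3)2 (cat.), CuI (cat.), Et3N, THF, rt
Reagents that add atoms: trimethylsilylacetylene 10, C#C[Si](C)(C)C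
Why: Sonogashira coupling; the C2–I bond is a vinylogous acyl iodide and should undergo fast oxidative addition to zerovalent palladium at room temperature.

Step 5
Reactants: 11 3,7,8-trimethoxy-2-[(trimethylsilyl)ethynyl]chromen-4-one
Product: 12 2-ethynyl-3,7,8-trimethoxychromen-4-one
Conditions: Bu4NF, AcOH, THF, −20 → 0 °C
Reagents that add atoms: none
Why: Fluoride-induced protodesilylation of the alkynylsilane, buffered with AcOH so that no basic species adds to the activated C2 position or to the conjugated alkyne.

Step 6
Reactants: 13 methyl vinyl ether; 14 chromium hexacarbonyl Cr(CO)6; 15 trimethyloxonium tetrafluoroborate Me3OBF4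
Product: 18 pentacarbonyl[methoxy(1-methoxyethenyl)carbene]chromium, via 1-methoxyvinyllithium 16 (not isolated), via lithium acylchromate 17 (not isolated)
Conditions: tBuLi, THF, −65 → 0 °C; Cr(CO)6, THF/Et2O, −78 °C → rt; then Me3OBF4, CH2Cl2, 0 °C
Reagents that add atoms: chromium hexacarbonyl 14, O=C=[Cr](=C=O)(=C=O)(=C=O)(=C=O)=C=O; trimethyloxonium tetrafluoroborate 15, C[O+](C)C.F[B-](F)(F)F
Why: α-Lithiation of the enol ether gives the 1-methoxyvinyl anion, which should add to a CO ligand of Cr(CO)6, and O-methylation of the acylchromate completes a standard Fischer carbene complex synthesis, as known for cyclic α-alkoxyalkenyl analogues.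

Step 7
Reactants: 12 2-ethynyl-3,7,8-trimethoxychromen-4-one; 18 pentacarbonyl[methoxy(1-methoxyethenyl)carbene]chromium
Product: 20 2-(2-hydroxy-4,5-dimethoxyphenyl)-3,7,8-trimethoxychromen-4-one, via tricarbonylchromium phenol complex 19 (not isolated)
Conditions: 18 (1.5 equiv), THF (0.05 M), 50 °C, Ar; then air, Et2O, rt
Reagents that add atoms: none
Why: Thermal loss of one CO from 18 should let the alkyne bind and insert into the Cr=C bond (C5'–C6'), CO then migrates onto the new carbene carbon (C1'–C2') to give a chromium-bound dienylketene, and ring closure (C2'–C3') followed by enolisation of the cyclohexadienone gives the phenol as its Cr(CO)3 complex 19, which air sets free. The closest known reaction type is the Dötz benzannulation of alkenyl(alkoxy)carbene chromium complexes with terminal alkynes, which is documented for α-alkoxyalkenyl complexes and for alkynes conjugated to carbonyl groups. Ring B closes by a 6π electrocyclisation of the metal-bound dienylketene, in which the CH2 terminus of the enol ether bonds to the ketene carbon. No stereocentre is formed. The step needs regioselective insertion, secured by the terminal alkyne: the chromonyl group is the large substituent and should end next to the CO-derived carbon, with the hydrogen next to the carbene carbon, so that C1' lies between C2'–OH and C6'–H while the carbene carbon and its neighbour become C5'–OMe and C4'–OMe. It also needs phenol formation over cyclobutenone, furan or two-alkyne products, which an alkenyl (not aryl) complex, THF, dilution and an excess of 18 should favour.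

Step 8
Reactants: 20 2-(2-hydroxy-4,5-dimethoxyphenyl)-3,7,8-trimethoxychromen-4-one
Product: 21 2-methoxy-5-(3,7,8-trimethoxy-4-oxochromen-2-yl)cyclohexa-2,5-diene-1,4-dione
Conditions: (NH4)2Ce(NO3)6 (2.2 equiv), MeCN/H2O, 0 °C
Reagents that add atoms: water, O
Why: Oxidative demethylation of a para-methoxyphenol: two-electron oxidation, capture of water at C5' and loss of methanol should give the para-quinone, while the C4' OMe survives as a vinylogous ester and the carbonyl-deactivated ring A is left alone.

Step 9
Reactants: 21 2-methoxy-5-(3,7,8-trimethoxy-4-oxochromen-2-yl)cyclohexa-2,5-diene-1,4-dione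
Product: 22 diplotrin A, 2-(2,5-dihydroxy-4-methoxyphenyl)-3,7,8-trimethoxychromen-4-one
Conditions: Na2S2O4, EtOAc/H2O, rt, Ar
Reagents that add atoms: none
Why: Dithionite reduction of a quinone to its hydroquinone, which should leave the chromone and the methyl ethers untouched.

**Compound list**
1 | 1,2,3-trimethoxybenzene | COc1cccc(OC)c1OC | starting material
2 | methoxyacetyl chloride | COCC(=O)Cl | starting material
3 | 2-methoxy-1-(2,3,4-trimethoxyphenyl)ethan-1-one | COCC(=O)c1ccc(OC)c(OC)c1OC | intermediate
4 | 1-(2-hydroxy-3,4-dimethoxyphenyl)-2-methoxyethan-1-one | COCC(=O)c1ccc(OC)c(OC)c1O | intermediate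
5 | N,N-dimethylformamide dimethyl acetal | COC(OC)N(C)C | starting material
6 | (Z)-3-(dimethylamino)-1-(2-hydroxy-3,4-dimethoxyphenyl)-2-methoxyprop-2-en-1-one | CN(C)/C=C(\OC)C(=O)c1ccc(OC)c(OC)c1O | intermediate
7 | 3,7,8-trimethoxychromen-4-one | COc1coc2c(OC)c(OC)ccc2c1=O | intermediate
8 | 2-lithio-3,7,8-trimethoxychromen-4-one | COc1c([Li])oc2c(OC)c(OC)ccc2c1=O | intermediate
9 | 2-iodo-3,7,8-trimethoxychromen-4-one | COc1c(I)oc2c(OC)c(OC)ccc2c1=O | intermediate
10 | trimethylsilylacetylene | C#C[Si](C)(C)C | starting material
11 | 3,7,8-trimethoxy-2-[(trimethylsilyl)ethynyl]chromen-4-one | COc1c(C#C[Si](C)(C)C)oc2c(OC)c(OC)ccc2c1=O | intermediate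
12 | 2-ethynyl-3,7,8-trimethoxychromen-4-one | C#Cc1oc2c(OC)c(OC)ccc2c(=O)c1OC | intermediate
13 | methyl vinyl ether | COC=C | starting material
14 | chromium hexacarbonyl Cr(CO)6 | O=C=[Cr](=C=O)(=C=O)(=C=O)(=C=O)=C=O | starting material
15 | trimethyloxonium tetrafluoroborate Me3OBF4 | C[O+](C)C.F[B-](F)(F)F | starting material
16 | 1-methoxyvinyllithium | [Li]C(=C)OC | intermediate
17 | lithium pentacarbonyl(2-methoxyprop-2-enoyl)chromate | [Li+].[O-]C(C(=C)OC)=[Cr](=C=O)(=C=O)(=C=O)(=C=O)=C=O | intermediate
18 | pentacarbonyl[methoxy(1-methoxyethenyl)carbene]chromium | COC(=C)C(OC)=[Cr](=C=O)(=C=O)(=C=O)(=C=O)=C=O | intermediate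
19 | tricarbonyl(η6-arene)chromium complex of phenol 20, chromium on ring B | COc1cc(O)c(-c2oc3c(OC)c(OC)ccc3c(=O)c2OC)cc1OC.O=C=[Cr](=C=O)=C=O | intermediate
20 | 2-(2-hydroxy-4,5-dimethoxyphenyl)-3,7,8-trimethoxychromen-4-one | COc1cc(O)c(-c2oc3c(OC)c(OC)ccc3c(=O)c2OC)cc1OC | intermediate
21 | 2-methoxy-5-(3,7,8-trimethoxy-4-oxochromen-2-yl)cyclohexa-2,5-diene-1,4-dione | COC1=CC(=O)C(c2oc3c(OC)c(OC)ccc3c(=O)c2OC)=CC1=O | intermediate
22 | diplotrin A, 2-(2,5-dihydroxy-4-methoxyphenyl)-3,7,8-trimethoxychromen-4-one | COc1cc(O)c(-c2oc3c(OC)c(OC)ccc3c(=O)c2OC)cc1O | target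

**Step count**
Total steps: 9. Longest linear sequence: 8 steps (steps 1–5 and 7–9, from 1 to 22); step 6 is a one-step side branch.

**Steps most likely to fail**

Step 7. The electron-poor, conjugated alkyne may insert slowly into the carbene complex, so that cyclobutenone, furan or two-alkyne pathways, or oligomerisation of the alkyne, take over. Fallback: from iodide 9, Suzuki–Miyaura coupling with commercial 2,4,5-trimethoxyphenylboronic acid (Pd(PPh3)4, K3PO4, dioxane, 90 °C) should give 3,7,8-trimethoxy-2-(2,4,5-trimethoxyphenyl)chromen-4-one F1. Oxidation with (NH4)2Ce(NO3)6 in MeCN/H2O at 0 °C should then remove both methyl groups of its only para-dimethoxy pair (C2'/C5') and rejoin the route at quinone 21.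

Step 3. The amide base or the lithiated chromone may add to C2 of unreacted 7, or the lithiated species may decompose before the iodine quench. Fallback: from ketone 4, a Kostanecki–Robinson reaction (Ac2O, NaOAc, 170 °C) should give 3,7,8-trimethoxy-2-methylchromen-4-one F2. SeO2 in dioxane at reflux should oxidise the activated 2-methyl group to 3,7,8-trimethoxy-4-oxochromene-2-carbaldehyde F3. Homologation with the Ohira–Bestmann reagent (dimethyl (1-diazo-2-oxopropyl)phosphonate, K2CO3, MeOH, 0 °C) should then give alkyne 12, bypassing steps 2 to 5.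

Step 5. Fluoride, acetate or traces of base may add in conjugate fashion to the liberated terminal alkyne, and the product may oligomerise during desilylation. Fallback: from iodide 9, Stille coupling with ethynyltributylstannane (Pd(PPh3)4, toluene, 60 °C) should install the terminal alkyne under neutral conditions and give 12 directly, replacing steps 4 and 5; this makes no new compound (entry F0).

**Further compounds**
F1 | step 7 | 3,7,8-trimethoxy-2-(2,4,5-trimethoxyphenyl)chromen-4-one | COc1cc(OC)c(-c2oc3c(OC)c(OC)ccc3c(=O)c2OC)cc1OC
F2 | step 3 | 3,7,8-trimethoxy-2-methylchromen-4-one | Cc1oc2c(OC)c(OC)ccc2c(=O)c1OC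
F3 | step 3 | 3,7,8-trimethoxy-4-oxochromene-2-carbaldehyde | O=Cc1oc2c(OC)c(OC)ccc2c(=O)c1OC
F0 | step 5 | none | none
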